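**Retrosynthetic overview**

- Target ⇒ oxolane-3-carbaldehyde + 3,4-dimethoxyphenyl Grignard reagent: the carbinol C–C bond is made last, and its configuration is relayed from ring C3 (magnesium chelate and Felkin–Anh model agree).
- Aldehyde ⇒ methyl ester ⇒ (S)-1-(3,4-dimethoxyphenyl)prop-2-en-1-ol + methyl 2-bromoacrylate: the oxolane is closed in one flask by making O1–C2 (conjugate addition) and then C3–C4 (5-exo radical closure); the vinyl terminus ends as the C4 methyl.
- Enabling feature: ring O1 sits between an unsubstituted C2H2, whose neighbour C3 bears a carbonyl-level carbon (a hidden acrylate), and benzylic C5, whose neighbour C4 bears a methyl (a hidden 1-arylallyl alcohol). The 4,5-trans/3,4-cis pattern is what a chair-like 5-exo transition state delivers.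
- Allylic alcohol ⇒ veratraldehyde + vinyl Grignard reagent, resolved by a lipase: C5 is the one stereocentre set by catalysis; C4, C3 and the carbinol centre are relayed from it by substrate control.
- Ring order: the oxolane is the only ring formed, in step 3.

Key step: step 3

Assumption: methyl 2-bromoacrylate and both Grignard reagents are bought as such; ring atoms are cited by the systematic oxolane locants (O1, C2H2, C3 with the side chain, C4 with the methyl, C5 with the aryl group).

**Route**

Step 1
Reactants: 1 3,4-dimethoxybenzaldehyde; 2 vinylmagnesium bromide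
Product: 3 rac-1-(3,4-dimethoxyphenyl)prop-2-en-1-ol
Conditions: 2 (THF solution), THF, 0 °C; aq NH4Cl
Reagents that add atoms: vinylmagnesium bromide (2), C=C[Mg]Br
Why: Grignard 1,2-addition of the vinyl nucleophile to the aromatic aldehyde gives the racemic secondary allylic alcohol, whose new stereocentre is left uncontrolled because the next step resolves it.

Step 2
Reactants: 3 rac-1-(3,4-dimethoxyphenyl)prop-2-en-1-ol
Product: 4 (1S)-1-(3,4-dimethoxyphenyl)prop-2-en-1-ol
Conditions: immobilised Candida antarctica lipase B (Novozym 435), vinyl acetate, MTBE, 30 °C, run to just past half conversion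
Reagents that add atoms: none
Why: Lipase-catalysed kinetic resolution by irreversible transesterification: by the empirical size rule for secondary alcohols (aryl large, vinyl medium) the enzyme should acetylate the (R)-alcohol and leave the (S)-alcohol, so that C5 of the target is set by catalysis.

Step 3
Reactants: 4 (1S)-1-(3,4-dimethoxyphenyl)prop-2-en-1-ol; 5 methyl 2-bromoacrylate
Product: 7 methyl (3R,4S,5S)-5-(3,4-dimethoxyphenyl)-4-methyloxolane-3-carboxylate, via bromo ester 6 (not isolated)
Conditions: KOt-Bu (10 mol %), THF, −40 °C, slow addition of 5; AcOH (10 mol %); then toluene, (Me3Si)3SiH (syringe pump), Et3B, air, 0 °C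
Reagents that add atoms: methyl 2-bromoacrylate (5), COC(=O)C(Br)=C
Why: The catalytic potassium alkoxide of 4 adds to the β-carbon of 5 (oxa-Michael addition, O1–C2) and proton transfer from more 4 carries the chain and leaves bromo ester 6 as both CHBr epimers; a silyl radical then takes the bromine from either epimer to give one planar α-ester radical at C3, which closes onto the internal vinyl carbon (C3–C4), and the exocyclic primary radical takes hydrogen from (Me3Si)3SiH to become the C4 methyl. The closest known reaction types are alkoxide conjugate addition to 2-haloacrylates and the reductive 5-exo cyclisation of β-allyloxy α-halo esters (Ueno–Stork-type), here run in one flask. The oxolane ring is closed in the 5-exo-trig mode by the radical C–C bond formation, the C–O bond having been made intermolecularly just before. C4 and C3 are both set in this closure by the existing C5 centre through a chair-like transition state with the C5 aryl group and the ester on the radical carbon pseudo-equatorial, which should give 4,5-trans and 3,4-cis. The step needs conjugate addition to win over loss of HBr and oligomerisation, which catalytic base, low temperature and protonation by the alcohol itself should secure, and it needs ring closure to outrun direct reduction of the radical, which the fast closure of 3-oxahex-5-enyl radicals and slow addition of the silane should secure; because both epimers of 6 funnel into the same radical, the step is stereoconvergent at C3.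

Step 4
Reactants: 7 methyl (3R,4S,5S)-5-(3,4-dimethoxyphenyl)-4-methyloxolane-3-carboxylate
Product: 8 (3R,4S,5S)-5-(3,4-dimethoxyphenyl)-4-methyloxolane-3-carbaldehyde
Conditions: i-Bu2AlH, CH2Cl2, −78 °C; MeOH, then aq potassium sodium tartrate
Reagents that add atoms: none
Why: Partial ester reduction with i-Bu2AlH: at −78 °C the tetrahedral aluminium hemiacetal, held by chelation to the β ring oxygen, should survive until the quench and release the aldehyde without touching the enolisable C3 centre.

Step 5
Reactants: 8 (3R,4S,5S)-5-(3,4-dimethoxyphenyl)-4-methyloxolane-3-carbaldehyde; 9 (3,4-dimethoxyphenyl)magnesium bromide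
Product: 10 (R)-(3,4-dimethoxyphenyl)[(3R,4S,5S)-5-(3,4-dimethoxyphenyl)-4-methyloxolan-3-yl]methanol
Conditions: MgBr2·OEt2, CH2Cl2, −78 °C; then 9 (THF solution), −78 °C; aq NH4Cl
Reagents that add atoms: (3,4-dimethoxyphenyl)magnesium bromide (9), COc1ccc([Mg]Br)cc1OC
Why: Chelation-assisted Grignard addition to an α-chiral aldehyde: the magnesium chelate between the carbonyl oxygen and ring O1 and the Felkin–Anh model (C4 with its cis methyl as the large substituent anti to the nucleophile) both present the same carbonyl face to the aryl group, which should set the carbinol centre as (R) under control of C3.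

**Compound list**

1 | 3,4-dimethoxybenzaldehyde | COc1ccc(C=O)cc1OC | starting material
2 | vinylmagnesium bromide | C=C[Mg]Br | starting material
3 | rac-1-(3,4-dimethoxyphenyl)prop-2-en-1-ol | COc1ccc(C(O)C=C)cc1OC | intermediate
4 | (1S)-1-(3,4-dimethoxyphenyl)prop-2-en-1-ol | C=C[C@H](O)c1ccc(OC)c(OC)c1 | intermediate
5 | methyl 2-bromoacrylate (methyl 2-bromoprop-2-enoate) | COC(=O)C(Br)=C | starting material
6 | methyl 2-bromo-3-{[(1S)-1-(3,4-dimethoxyphenyl)prop-2-en-1-yl]oxy}propanoate, both epimers at the CHBr carbon | COC(=O)C(Br)CO[C@@H](C=C)c1ccc(OC)c(OC)c1 | intermediate (not isolated)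
7 | methyl (3R,4S,5S)-5-(3,4-dimethoxyphenyl)-4-methyloxolane-3-carboxylate | COc1ccc([C@H]2OC[C@H](C(=O)OC)[C@@H]2C)cc1OC | intermediate
8 | (3R,4S,5S)-5-(3,4-dimethoxyphenyl)-4-methyloxolane-3-carbaldehyde | COc1ccc([C@H]2OC[C@H](C=O)[C@@H]2C)cc1OC | intermediate
9 | (3,4-dimethoxyphenyl)magnesium bromide | COc1ccc([Mg]Br)cc1OC | starting material
10 | (R)-(3,4-dimethoxyphenyl)[(3R,4S,5S)-5-(3,4-dimethoxyphenyl)-4-methyloxolan-3-yl]methanol | COc1ccc([C@H]2OC[C@H]([C@@H](O)c3ccc(OC)c(OC)c3)[C@@H]2C)cc1OC | target

**Step count and risks**

Total steps: 5. Longest linear sequence: 5 steps (1 → 3 → 4 → 7 → 8 → 10).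

Steps most likely to fail:

1. Step 3. The chair transition state with the ester pseudo-equatorial may be only modestly preferred over the ester-pseudo-axial and boat alternatives, so that cis selectivity between C3 and C4 is eroded and the C3 epimer forms beside 7. The fallback sets out from 7 as isolated together with its C3 epimer, methyl (3S,4S,5S)-5-(3,4-dimethoxyphenyl)-4-methyloxolane-3-carboxylate F1. LDA in THF at −78 °C should convert both epimers into one lithium ester enolate, lithium [(4S,5S)-5-(3,4-dimethoxyphenyl)-4-methyloxolan-3-ylidene](methoxy)methanolate F2. Kinetic protonation at −78 °C with the bulky donor 2,6-di-tert-butyl-4-methylphenol should then come from the face away from the neighbouring C4 methyl, placing the ester cis to that methyl and returning the material to the route at 7. C3 is then set by enolate protonation instead of by the radical transition state.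

2. Step 5. Facial selectivity in the addition to the aldehyde carbonyl may be insufficient, and the basic reagent may enolise 8 and erode C3. The fallback sets out from 8. Addition of 9 in THF without the chelating additive should give 10 mixed with its carbinol epimer, (S)-(3,4-dimethoxyphenyl)[(3R,4S,5S)-5-(3,4-dimethoxyphenyl)-4-methyloxolan-3-yl]methanol F3. Dess–Martin periodinane (NaHCO3, CH2Cl2) should converge both to one aryl ketone, (3,4-dimethoxyphenyl)[(3R,4S,5S)-5-(3,4-dimethoxyphenyl)-4-methyloxolan-3-yl]methanone F4. CBS reduction with BH3·SMe2 and 1-methyl-3,3-diphenyltetrahydro-1H,3H-pyrrolo[1,2-c][1,3,2]oxazaborole of the appropriate handedness in toluene at −20 °C should then deliver the (R)-carbinol under catalyst control and return to the route at 10. A substrate bias weak enough to make step 5 unselective should also be too weak to oppose the catalyst here.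

3. Step 4. The aluminium hemiacetal may collapse before the quench, leading to over-reduction to the primary alcohol, or the aldehyde may epimerise at C3 during work-up. The fallback sets out from 7. Full reduction with LiAlH4 in THF at 0 °C should give the primary alcohol [(3S,4S,5S)-5-(3,4-dimethoxyphenyl)-4-methyloxolan-3-yl]methanol F5. Oxidation with Dess–Martin periodinane buffered with NaHCO3 in CH2Cl2 at 0 °C then returns to the route at 8, under neutral conditions that should leave C3 untouched.

Further compounds
F1 | step 3 | methyl (3S,4S,5S)-5-(3,4-dimethoxyphenyl)-4-methyloxolane-3-carboxylate | COc1ccc([C@H]2OC[C@@H](C(=O)OC)[C@@H]2C)cc1OC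
F2 | step 3 | lithium [(4S,5S)-5-(3,4-dimethoxyphenyl)-4-methyloxolan-3-ylidene](methoxy)methanolate | COc1ccc([C@H]2OCC(=C(OC)O[Li])[C@@H]2C)cc1OC
F3 | step 5 | (S)-(3,4-dimethoxyphenyl)[(3R,4S,5S)-5-(3,4-dimethoxyphenyl)-4-methyloxolan-3-yl]methanol | COc1ccc([C@H]2OC[C@H]([C@H](O)c3ccc(OC)c(OC)c3)[C@@H]2C)cc1OC
F4 | step 5 | (3,4-dimethoxyphenyl)[(3R,4S,5S)-5-(3,4-dimethoxyphenyl)-4-methyloxolan-3-yl]methanone | COc1ccc([C@H]2OC[C@H](C(=O)c3ccc(OC)c(OC)c3)[C@@H]2C)cc1OC
F5 | step 4 | [(3S,4S,5S)-5-(3,4-dimethoxyphenyl)-4-methyloxolan-3-yl]methanol | COc1ccc([C@H]2OC[C@H](CO)[C@@H]2C)cc1OC
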